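Start from the time: Tuesday's flow tank and Friday's closed flask both give the mixture 2.5 min, the first as a mean stay and the second as a run. Set that time against one other, the life of the target.

| flask | substrate | remark | time |
|---|---|---|---|
| autumn | 22 mM | run made earlier |  |
| spring | 11 mM | run made earlier |  |
| dusk | 16 mM | run made earlier |  |
| Tuesday's | 22 mM | one stirred flow tank at steady state, fed with the mixture as stated, mean residence time 2.5 min |  |
| Friday's | 22 mM | everything together in a closed stirred flask, run for 2.5 min | 2.5 min |

| run | time / min | target / % | substrate / % |
|---|---|---|---|
| autumn | 0.167 | 13.4 | 87.3 |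
| autumn | 0.500 | 24.4 | 65.6 |
| autumn | 0.833 | 30.8 | 53.3 |
| autumn | 1.33 | 27.0 | 39.5 |
| autumn | 2.00 | 23.7 | 33.8 |
| autumn | 2.50 | 19.4 | 27.0 |
| spring | 0.200 | 12.8 | 83.7 |
| spring | 0.333 | 23.0 | 73.9 |
| spring | 0.500 | 27.2 | 64.0 |
| spring | 0.833 | 31.3 | 52.3 |
| spring | 1.50 | 31.8 | 34.6 |
| spring | 2.50 | 25.6 | 22.4 |
| dusk | 0.167 | 13.8 | 85.7 |
| dusk | 0.500 | 26.3 | 67.5 |
| dusk | 0.833 | 28.8 | 51.7 |
| dusk | 1.33 | 29.2 | 38.1 |
| dusk | 2.00 | 25.3 | 31.2 |
| dusk | 2.50 | 21.6 | 26.1 |

(readings scatter by 1 percentage point)

- the stated concentrations are those of everything mixed, before any reaction; amounts are the same in each set-up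
- the earlier runs were made in a closed, stirred flask

1. the set-up with the highest amount of target at the outlet or at the end, in percent of the substrate put in ("none" if the first two lie within 2 percentage points) (Tuesday's / Friday's / none)
2. amount of target at the outlet or at the end, in percent of the substrate put in, Tuesday's
3. amount of target at the outlet or at the end, in percent of the substrate put in, Friday's

Read the life from the autumn run between 1.33 min and 2.50 min. Target falls by 7.6 percentage points while substrate falls by 12 points. Read that substrate as target formed, and the target's loss comes to 20 points, so in these readings loss is larger than formation. The life then reads about 1.35 min: the target present divided by its rate of loss. The stay is about twice that life.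

In Tuesday's tank at steady state, formation balances loss, so, with converted substrate read as target formed, target equals substrate converted divided by one plus stay over life. By this estimate Tuesday's tank keeps 35.1% of what it converts as target. Friday's repeats the autumn charge and time, so expect near its reading of 19.4%. On the same estimate, Tuesday's tank matches that reading if it converts 55.3%.

The forecast gives 18.2% for Tuesday's and 20% for Friday's, and so none: “The two are within 2 points: none, narrowly.”

The flask gives 19.5% for Tuesday's and 20.0% for Friday's, so the answer is none.

    target ⇌ isomer of the product (K = 1.00, k = 0.00697 s⁻¹)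
    substrate + target → side product (k = 0.140 M⁻¹ s⁻¹)
    substrate ⇌ target + by-product (K = 0.0142 M, k = 0.0146 s⁻¹)
    target → over-reaction product (k = 0.00741 s⁻¹)

Tuesday's tank keeps 41.5% of its substrate and so converts 58.5%, and the life turns that into 20.5% of target against the 19.5% found. For a stay of 7.50 min, the same rule, counting the whole charge as converted, gives 15.3%, and the flow tank at that stay holds 13.0%.

(Readings and results stem from a simulated flask on assumed constants; the scatter is artificial.)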